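**Retrosynthetic overview**

1. The target is a biflavone in which C8 of an acacetin unit (flavone 1) carries, through an ether oxygen, C4′ of an apigenin unit (flavone 2). The plan rests on ring A of flavone 1, a benzene ring with oxygens on C5, C7, C8 and C8a, in which the C8a oxygen (later O1 of the pyranone) must be distinguishable from the C5 and C7 hydroxyls.
2. Last disconnection: the pyranone of flavone 2 is opened to a 1,3-diketone, made by C-acylation of a 2-hydroxyacetophenone enolate (Baker–Venkataraman logic) with the benzoic acid para to the ether oxygen.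
3. Before it: the pyranone of flavone 1 is opened at O1–C2 and C4–C4a to a single free phenol and a 3-(4-methoxyphenyl)propiolate (oxa-Michael addition, then Friedel–Crafts closure).
4. Key disconnection: ring A of flavone 1 at C4a–C8a and C5–C6, to a 4-aryloxy-3-silyloxycyclobutenone and a silyloxyethyne (Danheiser benzannulation). The cyclobutenone comes from an aryloxyketene and the same alkyne by (2+2) cycloaddition.
5. Order of ring formation: cyclobutenone, ring A of flavone 1, pyranone of flavone 1, pyranone of flavone 2. Both B rings and ring A of flavone 2 are bought.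

Key step: step 6

Remark: enol ether 22 is drawn as the Z isomer that anti addition should give; any E isomer is carried along, because the acid of step 9 should equilibrate the geometry before ring closure.

**Route**

Step 1
Reactants: 1 acetylene; 2 triisopropylsilyl trifluoromethanesulfonate
Product: 5 (triisopropylsilyloxy)ethyne, via lithium acetylide 3 (not isolated), via lithium ethynolate 4 (not isolated)
Conditions: HC≡CH (excess), n-BuLi, THF, −78 °C; t-BuOOLi (from t-BuOOH, LiN(SiMe3)2), −78 → −20 °C; 2, −78 → 0 °C; pentane, filtration through basic alumina, distillation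
Reagents that add atoms: tert-butyl hydroperoxide, CC(C)(C)OO
Why: Oxidation of a lithium acetylide by the electrophilic oxygen of lithium tert-butyl peroxide is an established route to lithium ynolates, and a bulky silyl triflate silylates such ynolates on oxygen, so the parent acetylide should give the silyl ynol ether in one flask.

Step 2
Reactants: 6 methyl 4-hydroxybenzoate; 7 tert-butyl bromoacetate
Product: 8 tert-butyl 2-[4-(methoxycarbonyl)phenoxy]acetate
Conditions: K2CO3, acetone, reflux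
Reagents that add atoms: none
Why: Williamson ether synthesis, in which the phenoxide displaces bromide from the activated α-bromo ester; the tert-butyl ester keeps the two carboxyl groups distinguishable.

Step 3
Reactants: 8 tert-butyl 2-[4-(methoxycarbonyl)phenoxy]acetate
Product: 9 2-[4-(methoxycarbonyl)phenoxy]acetic acid
Conditions: CF3CO2H, CH2Cl2, rt
Reagents that add atoms: none
Why: Acidolysis of the tert-butyl ester (loss of the tert-butyl cation as 2-methylpropene) frees the acetic acid and leaves the methyl benzoate untouched.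

Step 4
Reactants: 9 2-[4-(methoxycarbonyl)phenoxy]acetic acid
Product: 10 2-[4-(methoxycarbonyl)phenoxy]acetyl chloride
Conditions: (COCl)2, DMF (cat.), CH2Cl2, 0 °C → rt
Reagents that add atoms: oxalyl chloride, O=C(Cl)C(Cl)=O
Why: Standard acid chloride formation through the chloroiminium species from DMF and oxalyl chloride; the methyl ester and the aryl ether are inert.

Step 5
Reactants: 10 2-[4-(methoxycarbonyl)phenoxy]acetyl chloride; 5 (triisopropylsilyloxy)ethyne
Product: 12 methyl 4-{[2-oxo-4-(triisopropylsilyloxy)cyclobut-3-en-1-yl]oxy}benzoate (racemic), via aryloxyketene 11 (not isolated)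
Conditions: 5 (1.5 equiv), Et3N (slow addition), CH2Cl2, 0 °C → rt; rapid chromatography on neutral support
Reagents that add atoms: none
Why: Dehydrochlorination gives the electrophilic aryloxyketene, which the electron-rich ynol ether should trap in a regioselective (2+2) cycloaddition (unsubstituted alkyne carbon to the ketene carbonyl carbon), a known route to 3-silyloxycyclobutenones; the one stereocentre forms as a racemate and is erased in step 6.

Step 6
Reactants: 12 methyl 4-{[2-oxo-4-(triisopropylsilyloxy)cyclobut-3-en-1-yl]oxy}benzoate; 5 (triisopropylsilyloxy)ethyne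
Product: 17 methyl 4-[2-hydroxy-4,6-bis(triisopropylsilyloxy)phenoxy]benzoate, via vinylketene 13 (not isolated), via alkenylcyclobutenone 14 (not isolated), via dienylketene 15 (not isolated), via cyclohexadienone 16 (not isolated)
Conditions: 5 (2.5 equiv), toluene (0.05 M), 80 → 100 °C, Ar
Reagents that add atoms: none
Why: Heating should open 12 by four-electron conrotatory cleavage of the C(=O)–CH(OAr) bond, the aryloxy donor turning outward, to vinylketene 13; the ketene C=C then adds alkyne 5 by (2+2) cycloaddition to 14, which opens again to dienylketene 15, closes to cyclohexadienone 16 and tautomerises to phenol 17. The closest known reaction is the Danheiser benzannulation of cyclobutenones, 3-silyloxy ones included, with silyloxyalkynes to resorcinol monosilyl ethers. Ring A is closed by the six-electron disrotatory electrocyclisation that joins the ketene carbon (future C8a) to the aryloxy-bearing carbon (future C8), after the cycloaddition has made the C8a–C4a and C6–C5 bonds. No stereocentre is formed, and the racemic centre of 12 is lost on aromatisation. The step needs one orientation of the alkyne, which the polarity of both partners secures: the nucleophilic unsubstituted alkyne carbon attacks the ketene carbonyl carbon, so the new silyloxy group ends meta to the hydroxyl and the only free hydroxyl sits next to the aryloxy carbon. It also needs capture of 13 to outrun its dimerisation and its acylation of 17, for which excess 5 and dilution are used.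

Step 7
Reactants: 18 4-ethynylanisole; 19 di-tert-butyl dicarbonate
Product: 21 tert-butyl 3-(4-methoxyphenyl)prop-2-ynoate, via lithium arylacetylide 20 (not isolated)
Conditions: n-BuLi, THF, −78 °C; 19, −78 °C → rt
Reagents that add atoms: none
Why: Acylation of a lithium acetylide with di-tert-butyl dicarbonate is a standard preparation of tert-butyl alkynoates.

Step 8
Reactants: 17 methyl 4-[2-hydroxy-4,6-bis(triisopropylsilyloxy)phenoxy]benzoate; 21 tert-butyl 3-(4-methoxyphenyl)prop-2-ynoate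
Product: 22 tert-butyl (2Z)-3-{2-[4-(methoxycarbonyl)phenoxy]-3,5-bis(triisopropylsilyloxy)phenoxy}-3-(4-methoxyphenyl)prop-2-enoate
Conditions: Cs2CO3 (0.2 equiv), MeCN (dry), 60 °C
Reagents that add atoms: none
Why: Base-catalysed oxa-Michael addition of the only free phenol to the alkynoate, in which the vinyl anion is protonated by the next phenol so that substoichiometric carbonate suffices; anti addition should place the aryloxy group cis to the ester (Z), the geometry needed for ring closure.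

Step 9
Reactants: 22 tert-butyl (2Z)-3-{2-[4-(methoxycarbonyl)phenoxy]-3,5-bis(triisopropylsilyloxy)phenoxy}-3-(4-methoxyphenyl)prop-2-enoate
Product: 25 methyl 4-{[2-(4-methoxyphenyl)-4-oxo-5,7-bis(triisopropylsilyloxy)-4H-chromen-8-yl]oxy}benzoate, via carboxylic acid 23 (not isolated), via mixed anhydride 24 (not isolated)
Conditions: CF3CO2H, CH2Cl2, rt; concentrate; (CF3CO)2O, CH2Cl2, 0 °C → rt
Reagents that add atoms: none
Why: Acidolysis of the tert-butyl ester, activation as the mixed trifluoroacetic anhydride and intramolecular Friedel–Crafts acylation (Ruhemann-type flavone closure) onto the silyloxy-activated ring, whose only open position ortho to the enol ether oxygen is the future C4a, so a single regioisomer can form.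

Step 10
Reactants: 25 methyl 4-{[2-(4-methoxyphenyl)-4-oxo-5,7-bis(triisopropylsilyloxy)-4H-chromen-8-yl]oxy}benzoate
Product: 27 methyl 4-{[5,7-bis(benzyloxy)-2-(4-methoxyphenyl)-4-oxo-4H-chromen-8-yl]oxy}benzoate, via dicaesium diolate 26 (not isolated)
Conditions: CsF (5 equiv), BnBr (3 equiv), DMF, rt → 60 °C
Reagents that add atoms: benzyl bromide, BrCc1ccccc1
Why: Fluoride cleaves the aryl silyl ethers and the caesium phenoxides are benzylated in the same flask (Williamson), which exchanges base-labile for base-stable protection before the saponification; a C5 hydroxyl already freed in step 9 would be benzylated alike.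

Step 11
Reactants: 27 methyl 4-{[5,7-bis(benzyloxy)-2-(4-methoxyphenyl)-4-oxo-4H-chromen-8-yl]oxy}benzoate
Product: 28 4-{[5,7-bis(benzyloxy)-2-(4-methoxyphenyl)-4-oxo-4H-chromen-8-yl]oxy}benzoic acid
Conditions: LiOH·H2O, THF/MeOH/H2O, rt; aq. HCl to pH 3
Reagents that add atoms: lithium hydroxide, [Li+].[OH-]
Why: Saponification of the methyl benzoate; benzyl ethers, the diaryl ether and the 2-arylchromone should tolerate aqueous LiOH at room temperature.

Step 12
Reactants: 29 1-(2,4,6-trihydroxyphenyl)ethanone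
Product: 30 1-[2,4-bis(benzyloxy)-6-hydroxyphenyl]ethanone
Conditions: BnBr (2.05 equiv), K2CO3, DMF, rt
Reagents that add atoms: benzyl bromide, BrCc1ccccc1
Why: Williamson benzylation should stop at the 2,4-diether because the remaining hydroxyl is hydrogen-bonded to the acetyl carbonyl and is much less nucleophilic.

Step 13
Reactants: 28 4-{[5,7-bis(benzyloxy)-2-(4-methoxyphenyl)-4-oxo-4H-chromen-8-yl]oxy}benzoic acid; 30 1-[2,4-bis(benzyloxy)-6-hydroxyphenyl]ethanone
Product: 33 1-[2,4-bis(benzyloxy)-6-hydroxyphenyl]-3-(4-{[5,7-bis(benzyloxy)-2-(4-methoxyphenyl)-4-oxo-4H-chromen-8-yl]oxy}phenyl)propane-1,3-dione, via acid chloride 31 (not isolated), via dilithium dianion 32 (not isolated)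
Conditions: 28, 1-chloro-N,N,2-trimethylprop-1-en-1-amine, CH2Cl2, 0 °C → rt, concentrate; 30 (1.1 equiv), LiN(SiMe3)2 (3.3 equiv), THF, −78 → −10 °C; add 31 at −78 °C → rt; aq. HCl
Reagents that add atoms: none
Why: The α-chloroenamine converts the acid into its chloride under neutral conditions, and the enolate–phenoxide dianion of the acetophenone is C-acylated to the 1,3-diketone, the one-flask form of the Baker–Venkataraman sequence; the third equivalent of base deprotonates the diketone and prevents double acylation.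

Step 14
Reactants: 33 1-[2,4-bis(benzyloxy)-6-hydroxyphenyl]-3-(4-{[5,7-bis(benzyloxy)-2-(4-methoxyphenyl)-4-oxo-4H-chromen-8-yl]oxy}phenyl)propane-1,3-dione
Product: 34 5,7-bis(benzyloxy)-8-{4-[5,7-bis(benzyloxy)-4-oxo-4H-chromen-2-yl]phenoxy}-2-(4-methoxyphenyl)-4H-chromen-4-one
Conditions: AcOH, H2SO4 (cat.), 60 °C
Reagents that add atoms: none
Why: Acid-catalysed cyclodehydration of the 2-hydroxyaryl 1,3-diketone (hemiketal formation and loss of water) closes the pyranone of flavone 2, the standard end of a Baker–Venkataraman flavone synthesis.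

Step 15
Reactants: 34 5,7-bis(benzyloxy)-8-{4-[5,7-bis(benzyloxy)-4-oxo-4H-chromen-2-yl]phenoxy}-2-(4-methoxyphenyl)-4H-chromen-4-one
Product: 35 5,7-dihydroxy-8-[4-(5,7-dihydroxy-4-oxo-4H-chromen-2-yl)phenoxy]-2-(4-methoxyphenyl)-4H-chromen-4-one
Conditions: H2 (1 atm), 10% Pd/C, THF/MeOH, rt
Reagents that add atoms: none
Why: Hydrogenolysis of the four benzyl ethers over palladium should leave the aryl methyl ether, the diaryl ether and the chromone double bonds, which are not reduced at balloon pressure and room temperature.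

**Compound list**

1 | acetylene | C#C | starting material
2 | triisopropylsilyl trifluoromethanesulfonate | CC(C)[Si](OS(=O)(=O)C(F)(F)F)(C(C)C)C(C)C | starting material
3 | lithium acetylide | [Li+].[C-]#C | intermediate
4 | lithium ethynolate | [Li+].[O-]C#C | intermediate
5 | (triisopropylsilyloxy)ethyne | C#CO[Si](C(C)C)(C(C)C)C(C)C | intermediate
6 | methyl 4-hydroxybenzoate | COC(=O)c1ccc(O)cc1 | starting material
7 | tert-butyl bromoacetate | CC(C)(C)OC(=O)CBr | starting material
8 | tert-butyl 2-[4-(methoxycarbonyl)phenoxy]acetate | COC(=O)c1ccc(OCC(=O)OC(C)(C)C)cc1 | intermediate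
9 | 2-[4-(methoxycarbonyl)phenoxy]acetic acid | COC(=O)c1ccc(OCC(=O)O)cc1 | intermediate
10 | 2-[4-(methoxycarbonyl)phenoxy]acetyl chloride | COC(=O)c1ccc(OCC(=O)Cl)cc1 | intermediate
11 | methyl 4-[(2-oxoethenyl)oxy]benzoate (aryloxyketene) | COC(=O)c1ccc(OC=C=O)cc1 | intermediate
12 | methyl 4-{[2-oxo-4-(triisopropylsilyloxy)cyclobut-3-en-1-yl]oxy}benzoate, racemic | O=C1C=C(O[Si](C(C)C)(C(C)C)C(C)C)C1Oc1ccc(C(=O)OC)cc1 | intermediate
13 | methyl 4-{[(1Z)-4-oxo-2-(triisopropylsilyloxy)buta-1,3-dien-1-yl]oxy}benzoate (vinylketene) | O=C=C/C(O[Si](C(C)C)(C(C)C)C(C)C)=C/Oc1ccc(C(=O)OC)cc1 | intermediate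
14 | methyl 4-{[(Z)-2-[2-oxo-4-(triisopropylsilyloxy)cyclobut-3-en-1-yl]-2-(triisopropylsilyloxy)ethenyl]oxy}benzoate, racemic | O=C1C=C(O[Si](C(C)C)(C(C)C)C(C)C)C1/C(O[Si](C(C)C)(C(C)C)C(C)C)=C/Oc1ccc(C(=O)OC)cc1 | intermediate
15 | methyl 4-{[(1Z,3E)-6-oxo-2,4-bis(triisopropylsilyloxy)hexa-1,3,5-trien-1-yl]oxy}benzoate (dienylketene) | O=C=C/C(O[Si](C(C)C)(C(C)C)C(C)C)=C\C(O[Si](C(C)C)(C(C)C)C(C)C)=C\Oc1ccc(C(=O)OC)cc1 | intermediate
16 | methyl 4-{[2-oxo-4,6-bis(triisopropylsilyloxy)cyclohexa-3,5-dien-1-yl]oxy}benzoate, racemic | O=C1C=C(O[Si](C(C)C)(C(C)C)C(C)C)C=C(O[Si](C(C)C)(C(C)C)C(C)C)C1Oc1ccc(C(=O)OC)cc1 | intermediate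
17 | methyl 4-[2-hydroxy-4,6-bis(triisopropylsilyloxy)phenoxy]benzoate | COC(=O)c1ccc(Oc2c(O)cc(O[Si](C(C)C)(C(C)C)C(C)C)cc2O[Si](C(C)C)(C(C)C)C(C)C)cc1 | intermediate
18 | 4-ethynylanisole | C#Cc1ccc(OC)cc1 | starting material
19 | di-tert-butyl dicarbonate | CC(C)(C)OC(=O)OC(=O)OC(C)(C)C | starting material
20 | lithium (4-methoxyphenyl)acetylide | [Li+].[C-]#Cc1ccc(OC)cc1 | intermediate
21 | tert-butyl 3-(4-methoxyphenyl)prop-2-ynoate | COc1ccc(C#CC(=O)OC(C)(C)C)cc1 | intermediate
22 | tert-butyl (2Z)-3-{2-[4-(methoxycarbonyl)phenoxy]-3,5-bis(triisopropylsilyloxy)phenoxy}-3-(4-methoxyphenyl)prop-2-enoate | COC(=O)c1ccc(Oc2c(O/C(=C\C(=O)OC(C)(C)C)c3ccc(OC)cc3)cc(O[Si](C(C)C)(C(C)C)C(C)C)cc2O[Si](C(C)C)(C(C)C)C(C)C)cc1 | intermediate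
23 | (2Z)-3-{2-[4-(methoxycarbonyl)phenoxy]-3,5-bis(triisopropylsilyloxy)phenoxy}-3-(4-methoxyphenyl)prop-2-enoic acid | COC(=O)c1ccc(Oc2c(O/C(=C\C(=O)O)c3ccc(OC)cc3)cc(O[Si](C(C)C)(C(C)C)C(C)C)cc2O[Si](C(C)C)(C(C)C)C(C)C)cc1 | intermediate
24 | mixed anhydride of 23 with trifluoroacetic acid | COC(=O)c1ccc(Oc2c(O/C(=C\C(=O)OC(=O)C(F)(F)F)c3ccc(OC)cc3)cc(O[Si](C(C)C)(C(C)C)C(C)C)cc2O[Si](C(C)C)(C(C)C)C(C)C)cc1 | intermediate
25 | methyl 4-{[2-(4-methoxyphenyl)-4-oxo-5,7-bis(triisopropylsilyloxy)-4H-chromen-8-yl]oxy}benzoate | COc1ccc(-c2cc(=O)c3c(O[Si](C(C)C)(C(C)C)C(C)C)cc(O[Si](C(C)C)(C(C)C)C(C)C)c(Oc4ccc(C(=O)OC)cc4)c3o2)cc1 | intermediate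
26 | dicaesium salt of methyl 4-{[5,7-dihydroxy-2-(4-methoxyphenyl)-4-oxo-4H-chromen-8-yl]oxy}benzoate | [Cs+].[Cs+].COc1ccc(-c2cc(=O)c3c([O-])cc([O-])c(Oc4ccc(C(=O)OC)cc4)c3o2)cc1 | intermediate
27 | methyl 4-{[5,7-bis(benzyloxy)-2-(4-methoxyphenyl)-4-oxo-4H-chromen-8-yl]oxy}benzoate | COc1ccc(-c2cc(=O)c3c(OCc5ccccc5)cc(OCc5ccccc5)c(Oc4ccc(C(=O)OC)cc4)c3o2)cc1 | intermediate
28 | 4-{[5,7-bis(benzyloxy)-2-(4-methoxyphenyl)-4-oxo-4H-chromen-8-yl]oxy}benzoic acid | COc1ccc(-c2cc(=O)c3c(OCc5ccccc5)cc(OCc5ccccc5)c(Oc4ccc(C(=O)O)cc4)c3o2)cc1 | intermediate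
29 | 1-(2,4,6-trihydroxyphenyl)ethanone | CC(=O)c1c(O)cc(O)cc1O | starting material
30 | 1-[2,4-bis(benzyloxy)-6-hydroxyphenyl]ethanone | CC(=O)c1c(O)cc(OCc2ccccc2)cc1OCc1ccccc1 | intermediate
31 | 4-{[5,7-bis(benzyloxy)-2-(4-methoxyphenyl)-4-oxo-4H-chromen-8-yl]oxy}benzoyl chloride | COc1ccc(-c2cc(=O)c3c(OCc5ccccc5)cc(OCc5ccccc5)c(Oc4ccc(C(=O)Cl)cc4)c3o2)cc1 | intermediate
32 | dilithium enolate–phenoxide of 30 | [Li+].[Li+].C=C([O-])c1c([O-])cc(OCc2ccccc2)cc1OCc1ccccc1 | intermediate
33 | 1-[2,4-bis(benzyloxy)-6-hydroxyphenyl]-3-(4-{[5,7-bis(benzyloxy)-2-(4-methoxyphenyl)-4-oxo-4H-chromen-8-yl]oxy}phenyl)propane-1,3-dione | COc1ccc(-c2cc(=O)c3c(OCc5ccccc5)cc(OCc5ccccc5)c(Oc4ccc(C(=O)CC(=O)c5c(O)cc(OCc6ccccc6)cc5OCc5ccccc5)cc4)c3o2)cc1 | intermediate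
34 | 5,7-bis(benzyloxy)-8-{4-[5,7-bis(benzyloxy)-4-oxo-4H-chromen-2-yl]phenoxy}-2-(4-methoxyphenyl)-4H-chromen-4-one | COc1ccc(-c2cc(=O)c3c(OCc5ccccc5)cc(OCc5ccccc5)c(Oc4ccc(-c5cc(=O)c6c(OCc7ccccc7)cc(OCc7ccccc7)cc6o5)cc4)c3o2)cc1 | intermediate
35 | 5,7-dihydroxy-8-[4-(5,7-dihydroxy-4-oxo-4H-chromen-2-yl)phenoxy]-2-(4-methoxyphenyl)-4H-chromen-4-one | COc1ccc(-c2cc(=O)c3c(O)cc(O)c(Oc4ccc(-c5cc(=O)c6c(O)cc(O)cc6o5)cc4)c3o2)cc1 | target

**Step count**

Total step count: 15. Longest linear sequence: 12 steps (2–6, 8–11, 13–15).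

**Steps most likely to fail**

Step 6 (key benzannulation). Capture of vinylketene 13 by alkyne 5 may lose to thermal 1,3-silyl migration in 5 (to the silylketene), to dimerisation of 13, or to acylation of the product phenol by 13. The fallback gives up the silyl ynol ether as ketenophile and the all-silyl protection; it sets out from 12 and returns to the route at 27. Cyclobutenone 12 is heated with commercial ethoxyethyne (toluene, 80 °C, sealed tube), the most robust ketenophile of this benzannulation, to give methyl 4-[4-ethoxy-2-hydroxy-6-(triisopropylsilyloxy)phenoxy]benzoate F1. Addition to 21 as in step 8 should give tert-butyl (2Z)-3-{5-ethoxy-2-[4-(methoxycarbonyl)phenoxy]-3-(triisopropylsilyloxy)phenoxy}-3-(4-methoxyphenyl)prop-2-enoate F2. CF3CO2H and then (CF3CO)2O as in step 9 pass through the corresponding acid F3 and its mixed trifluoroacetic anhydride F4 to methyl 4-{[5-ethoxy-2-(4-methoxyphenyl)-4-oxo-7-(triisopropylsilyloxy)-4H-chromen-8-yl]oxy}benzoate F5. BCl3 (CH2Cl2, −78 → 0 °C) should remove only the ethyl group peri to the C4 carbonyl (chelation-assisted dealkylation; the 4′-methyl ether is not chelated) to give methyl 4-{[5-hydroxy-2-(4-methoxyphenyl)-4-oxo-7-(triisopropylsilyloxy)-4H-chromen-8-yl]oxy}benzoate F6. CsF, K2CO3 and BnBr in DMF at 60 °C then convert F6 through diolate 26 into 27.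

Step 1 (silyl ynol ether). Monolithium acetylide 3 may disproportionate to Li2C2 before it is oxidised, ynolate 4 may be silylated on carbon to the silylketene, and the volatile, hydrolytically labile product may be lost on isolation. The fallback avoids the ynolate; it sets out from 2 and returns at 5. Freshly prepared anhydrous chloroacetaldehyde is silylated with 2 and Et3N (CH2Cl2, 0 °C) to the enol ether [(Z)-2-chloroethenyl]oxy-tri(propan-2-yl)silane F7. LiN(iPr)2 (1 equiv, THF, −78 °C) then eliminates hydrogen chloride by anti elimination to give 5, in the way ethoxyethyne is made from 2-halovinyl ethers.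

Step 8 (oxa-Michael addition). Conjugate addition of the hindered phenoxide to the donor-substituted alkynoate may be slow, and silyl groups may be transferred between phenoxides under the basic conditions. The fallback builds the pyranone by carbonylation and makes steps 7, 8 and 9 unnecessary; it sets out from 17 and returns at 25. Iodination ortho to the hydroxyl (N-iodosuccinimide, CH2Cl2, −20 °C; the other free position lies between two triisopropylsilyloxy groups and is shielded) should give methyl 4-[2-hydroxy-3-iodo-4,6-bis(triisopropylsilyloxy)phenoxy]benzoate F8. Palladium-catalysed carbonylative Sonogashira coupling with 18 (PdCl2(dppf), CO, Et2NH, 60 °C) gives the alkynone methyl 4-{2-hydroxy-3-[3-(4-methoxyphenyl)prop-2-ynoyl]-4,6-bis(triisopropylsilyloxy)phenoxy}benzoate F9, which should close in the same flask by amine-promoted 6-endo oxa-Michael addition to flavone 25.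

**Further compounds**

F1 | step 6 | methyl 4-[4-ethoxy-2-hydroxy-6-(triisopropylsilyloxy)phenoxy]benzoate | COC(=O)c1ccc(Oc2c(O)cc(OCC)cc2O[Si](C(C)C)(C(C)C)C(C)C)cc1
F2 | step 6 | tert-butyl (2Z)-3-{5-ethoxy-2-[4-(methoxycarbonyl)phenoxy]-3-(triisopropylsilyloxy)phenoxy}-3-(4-methoxyphenyl)prop-2-enoate | COC(=O)c1ccc(Oc2c(O/C(=C\C(=O)OC(C)(C)C)c3ccc(OC)cc3)cc(OCC)cc2O[Si](C(C)C)(C(C)C)C(C)C)cc1
F3 | step 6 | (2Z)-3-{5-ethoxy-2-[4-(methoxycarbonyl)phenoxy]-3-(triisopropylsilyloxy)phenoxy}-3-(4-methoxyphenyl)prop-2-enoic acid | COC(=O)c1ccc(Oc2c(O/C(=C\C(=O)O)c3ccc(OC)cc3)cc(OCC)cc2O[Si](C(C)C)(C(C)C)C(C)C)cc1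
F4 | step 6 | mixed anhydride of F3 with trifluoroacetic acid | COC(=O)c1ccc(Oc2c(O/C(=C\C(=O)OC(=O)C(F)(F)F)c3ccc(OC)cc3)cc(OCC)cc2O[Si](C(C)C)(C(C)C)C(C)C)cc1
F5 | step 6 | methyl 4-{[5-ethoxy-2-(4-methoxyphenyl)-4-oxo-7-(triisopropylsilyloxy)-4H-chromen-8-yl]oxy}benzoate | COc1ccc(-c2cc(=O)c3c(OCC)cc(O[Si](C(C)C)(C(C)C)C(C)C)c(Oc4ccc(C(=O)OC)cc4)c3o2)cc1
F6 | step 6 | methyl 4-{[5-hydroxy-2-(4-methoxyphenyl)-4-oxo-7-(triisopropylsilyloxy)-4H-chromen-8-yl]oxy}benzoate | COc1ccc(-c2cc(=O)c3c(O)cc(O[Si](C(C)C)(C(C)C)C(C)C)c(Oc4ccc(C(=O)OC)cc4)c3o2)cc1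
F7 | step 1 | [(Z)-2-chloroethenyl]oxy-tri(propan-2-yl)silane | Cl/C=C\O[Si](C(C)C)(C(C)C)C(C)C
F8 | step 8 | methyl 4-[2-hydroxy-3-iodo-4,6-bis(triisopropylsilyloxy)phenoxy]benzoate | COC(=O)c1ccc(Oc2c(O)c(I)c(O[Si](C(C)C)(C(C)C)C(C)C)cc2O[Si](C(C)C)(C(C)C)C(C)C)cc1
F9 | step 8 | methyl 4-{2-hydroxy-3-[3-(4-methoxyphenyl)prop-2-ynoyl]-4,6-bis(triisopropylsilyloxy)phenoxy}benzoate | COC(=O)c1ccc(Oc2c(O)c(C(=O)C#Cc3ccc(OC)cc3)c(O[Si](C(C)C)(C(C)C)C(C)C)cc2O[Si](C(C)C)(C(C)C)C(C)C)cc1
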